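We cannot read the order in partner directly off the readings: no two earlier runs differ in partner alone, and Monday's first reading already shows 66.3 % starting material left, past the 5.0 % conversion asked about.

| setting | Monday's | Sunday's | Saturday's | flask |
|---|---|---|---|---|
| starting material | 0.17 M | 0.38 M | 0.25 M | 0.25 M |
| partner | 0.50 M | 0.50 M | 1 M | 0.500 M |
| free catalyst | 2.3 mM | 2.3 mM | 2.3 mM | 2.3 mM |
| remark | run made earlier | run made earlier | run made earlier |  |

| run | time / min | target / % | starting material / % |
|---|---|---|---|
| Monday's | 0.500 | 8.2 | 66.3 |
| Monday's | 1.33 | 30.6 | 38.9 |
| Monday's | 2.50 | 59.4 | 20.9 |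
| Monday's | 4.00 | 81.5 | 8.8 |
| Sunday's | 1.00 | 17.7 | 51.9 |
| Sunday's | 2.00 | 40.9 | 32.2 |
| Sunday's | 3.00 | 60.1 | 19.6 |
| Sunday's | 4.00 | 75.0 | 12.0 |
| Saturday's | 1.00 | 11.2 | 59.2 |
| Saturday's | 2.00 | 30.3 | 39.0 |
| Saturday's | 3.00 | 48.1 | 28.1 |
| Saturday's | 4.00 | 62.6 | 18.9 |

(scatter of a reading: 0.5 percentage points)

* apparent order in partner when 5.0 % of the starting material are converted (percent change of the rate of making target for one percent more partner charged)

What we can do is compare clocks in logarithms. Saturday's run has our flask's charge of starting material and twice its c(partner), so we need our flask's pace, and two extreme versions of it can be solved in the head. If our flask kept Monday's pace, Monday's 30.6 % target at 1.33 min matches Saturday's 30.3 % at 2.00 min within the scatter, and the logarithm of that time ratio over the logarithm of the partner ratio gives −0.589. If it kept Sunday's pace, 60.1 % at 3.00 min against Saturday's 62.6 % at 4.00 min gives roughly −0.415. The real flask should lie between them, since its c(starting material) of 0.25 M lies between Monday's and Sunday's, and at 4.00 min Monday's target stands above Sunday's. On a logarithmic scale of charge it sits 0.479 of the way from Monday to Sunday, so we commit to −0.505. This is the partner exponent: the logarithm of the time ratio between two flasks reaching the same level of target, over the logarithm of their partner ratio. It is read at those two target levels, and we carry it to 5.0 % conversion as our estimate.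

The forecast says −0.45, within −0.7 to −0.25, on this ground: “Doubling partner therefore slows this step”.

The simulation gives −0.33, above our −0.505.

    starting material + free catalyst ⇌ free catalyst + open intermediate (K = 2.10, k = 1200 M⁻¹ min⁻¹)
    free catalyst + open intermediate ⇌ catalyst intermediate (K = 290 M⁻¹, k = 1300 M⁻¹ min⁻¹)
    partner + catalyst intermediate → free catalyst + target (k = 270 M⁻¹ min⁻¹)
    partner + free catalyst ⇌ idle complex, settled at all times (K = 3.50 M⁻¹)

At 5.0 % conversion the flask holds 61.3 % of its catalyst as idle complex, an off-cycle form, against 35.2 % free catalyst and 3.50 % catalyst intermediate, and the equilibrium constant of that joining times charged partner is 1.8. Our exponent stretches the clock by 1.42 on doubling partner, so the flask's 45.3 % target at 2.00 min belongs on Saturday's curve at 2.84 min, where Saturday's readings run from 30.3 % at 2.00 min to 48.1 % at 3.00 min.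

(The earlier runs and the new flask were generated by integration with constants of no real substance; scatter was added.)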